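**Plan**

- Labels: ring A = the styryl 3,5-dihydroxyphenyl; rings B and C = the benzo and dioxane rings of the 2,3-dihydro-1,4-benzodioxine (O-1, C-2, C-3, O-4, C-4a, C-5 to C-8, C-8a); ring D = the 3,5-dihydroxyphenyl on C-2; ring E = the catechol on C-3.
- Retrosynthetic cuts: the six aryl O–CH2OMe bonds; then, in one operation, the C-6–vinyl bond and the O-1–C-8a bond of ring C (to an open-chain 2-bromo-5-iodophenyl ether of a threo aryloxy alcohol plus 3,5-bis(methoxymethoxy)styrene); then the carbinol C–H bond (to a racemic α-aryloxy ketone), the O-4–C-3 bond (phenol plus diazo ketone) and the CH2–ring E bond (acetophenone plus aryl bromide).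
- Forward order: the two-carbon chain between rings D and E is made first, ring B is attached through O-4, both stereocentres are set, then ring C is closed and the ring A styrene attached in the same flask, and the phenols are freed last.
- Enabling feature: ring B is 1,2,4-substituted, with the vinyl carbon on C-6 para to C-8a (O-1, bonded to C-2) and meta to C-4a (O-4, bonded to C-3). 2-Bromo-5-iodophenol carries this pattern (OH = O-4, Br at the future C-8a, I at the future C-6), so the weaker C–I bond takes the styrene first and the C–Br bond, ortho to the ether oxygen, is then within reach of the C-2 hydroxyl for a six-membered ring closure.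
- Stereochemistry: both centres come from one ruthenium-catalysed asymmetric transfer hydrogenation with dynamic kinetic resolution (catalyst-controlled carbinol, racemising α-aryloxy centre funnelled to the threo isomer). The ring closure forms an O–aryl bond and touches neither centre, so threo becomes trans-(2R,3R); the E alkene comes from the syn-insertion/syn-elimination of the Heck event.

Key step: step 9

Remark: the syn (threo) sense of the dynamic kinetic resolution in step 6 is assumed from the behaviour of benzoins and other α-oxygenated aryl ketones under the same catalysis.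

**Step 1**
Reactants: 1 3',5'-dihydroxyacetophenone
Product: 2 3',5'-bis(methoxymethoxy)acetophenone
Conditions: MOMCl (2.5 equiv), i-Pr2NEt (3 equiv), CH2Cl2, 0 °C to rt
Reagents that add atoms: chloromethyl methyl ether, COCCl
Why: Williamson-type O-alkylation of both phenols with the α-chloro ether should give the bis(methoxymethyl) acetal, which tolerates the bases and the palladium, rhodium and ruthenium catalysts used later and is removed with acid at the end; no stereocentre is involved.

**Step 2**
Reactants: 3 4-bromocatechol
Product: 4 4-bromo-1,2-bis(methoxymethoxy)benzene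
Conditions: MOMCl (2.5 equiv), i-Pr2NEt (3 equiv), CH2Cl2, 0 °C to rt
Reagents that add atoms: chloromethyl methyl ether, COCCl
Why: the same Williamson-type acetal formation should mask both catechol oxygens of the future ring E and leave the aryl bromide for the coupling; no stereocentre is involved.

**Step 3**
Reactants: 2 3',5'-bis(methoxymethoxy)acetophenone; 4 4-bromo-1,2-bis(methoxymethoxy)benzene
Product: 5 tetrakis(methoxymethoxy)deoxybenzoin
Conditions: Pd2(dba)3 (1.5 mol%), Xantphos (3.6 mol%), NaOt-Bu (1.3 equiv), THF, 70 °C
Reagents that add atoms: none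
Why: palladium-catalysed ketone α-arylation (Buchwald–Hartwig-type enolate arylation), in which the aryl bromide adds oxidatively to zerovalent palladium, the sodium enolate of 2 exchanges for bromide and reductive elimination joins ring E to the methyl carbon, with the wide-bite-angle diphosphine and the more acidic product (held as its enolate) favouring monoarylation; no stereocentre is formed.

**Step 4**
Reactants: 5 tetrakis(methoxymethoxy)deoxybenzoin
Product: 6 diazo ketone
Conditions: 4-acetamidobenzenesulfonyl azide (1.2 equiv), DBU (1.5 equiv), MeCN, 0 °C to rt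
Reagents that add atoms: 4-acetamidobenzenesulfonyl azide, CC(=O)Nc1ccc(cc1)S(=O)(=O)N=[N+]=[N-]
Why: Regitz diazo transfer, in which DBU deprotonates the methylene flanked by the carbonyl and ring E and the enolate attacks the terminal azide nitrogen, the sulfonamide leaving under non-acidic conditions that spare the acetals; the diazo carbon is not a stereocentre.

**Step 5**
Reactants: 6 diazo ketone; 7 2-bromo-5-iodophenol
Product: 8 racemic α-aryloxy ketone
Conditions: Rh2(OAc)4 (1 mol%), CH2Cl2, rt, slow addition of 6 to 7 (1.3 equiv)
Reagents that add atoms: none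
Why: rhodium-carbenoid O–H insertion, in which loss of dinitrogen gives an electrophilic donor/acceptor carbenoid, the phenol oxygen adds to form an oxonium ylide and a 1,2-proton shift delivers the aryl ether with both halogens untouched; the new centre is formed racemic on purpose, since it is configurationally labile (benzylic and α to the ketone) and is set in the next step.

**Step 6**
Reactants: 8 racemic α-aryloxy ketone
Product: 9 (1R,2R)-threo aryloxy alcohol
Conditions: RuCl[(S,S)-TsDPEN](p-cymene) (2 mol%), HCO2H/Et3N (5:2), DMF, 40 °C
Reagents that add atoms: none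
Why: Noyori-type asymmetric transfer hydrogenation with dynamic kinetic resolution, in which triethylamine racemises the acidic α-aryloxy benzylic centre faster than reduction, the (S,S)-catalyst delivers hydride through the six-membered N–H/Ru–H transition state with ring D held against the η6-arene so that the carbinol is R (the spatial sense of (S)-1-phenylethanol), and only the α-epimer leading to the syn (threo) aryloxy alcohol should be reduced rapidly, as with benzoins, so that both centres, (1R,2R), are set from the racemate while the aryl halides stay inert to the ruthenium hydride.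

**Step 7**
Reactants: 10 3,5-dihydroxybenzaldehyde
Product: 11 3,5-bis(methoxymethoxy)benzaldehyde
Conditions: MOMCl (2.5 equiv), i-Pr2NEt (3 equiv), CH2Cl2, 0 °C to rt
Reagents that add atoms: chloromethyl methyl ether, COCCl
Why: Williamson-type acetal formation on the two phenols should proceed without touching the aldehyde; no stereocentre is involved.

**Step 8**
Reactants: 11 3,5-bis(methoxymethoxy)benzaldehyde
Product: 12 3,5-bis(methoxymethoxy)styrene
Conditions: Ph3PCH3Br (1.3 equiv), KOt-Bu (1.25 equiv), THF, 0 °C to rt
Reagents that add atoms: methyltriphenylphosphonium bromide, C[P+](c1ccccc1)(c1ccccc1)c1ccccc1.[Br-]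
Why: Wittig methylenation with the non-stabilised ylide should convert the aldehyde into the terminal alkene under conditions that leave the aryl acetals alone; no stereo element arises.

**Step 9**
Reactants: 9 (1R,2R)-threo aryloxy alcohol; 12 3,5-bis(methoxymethoxy)styrene
Product: 14 hexa-O-methoxymethyl cassigarol E, via open-chain Heck product 13 (not isolated)
Conditions: 12 (1.05 equiv), Pd2(dba)3 (2.5 mol%), t-BuXPhos (10 mol%), Cs2CO3 (3 equiv), toluene, 70 °C, then 100 °C
Reagents that add atoms: none
Why: Zerovalent palladium inserts first into the weaker, unhindered C–I bond of 9; syn-carbopalladation of the terminal carbon of 12 and syn β-hydride elimination then give the E-stilbene 13 (Mizoroki–Heck reaction, with couplings of aryl iodides and 3,5-dioxygenated styrenes as the closest precedent), and the base returns the catalyst. With the iodide used up, oxidative addition into the C–Br bond ortho to the ether oxygen is followed by carbonate-assisted exchange of bromide for the C-1 alkoxide and C–O reductive elimination (Buchwald–Hartwig-type intramolecular etherification, as known for 2-(2-bromophenoxy)ethanols with secondary hydroxyls), so ring C closes by aryl C–O bond formation through a seven-membered oxapalladacycle to the six-membered dioxane. No new stereocentre arises: no bond at C-1 or C-2 of 9 is broken, so the (1R,2R)-threo array is carried with retention into the trans-(2R,3R) ring, and the only new stereo element, the alkene, is E because of the syn-insertion/syn-elimination sequence. The step needs C–I to react before C–Br (secured by bond strength, by the ortho substituent at C–Br and by only 1.05 equiv of 12, which leaves no alkene for a second Heck coupling), arylation at the terminal alkene carbon (neutral, halide-bound pathway), and reductive elimination faster than β-hydride elimination from the palladium alkoxide (secured by the bulky di-tert-butyl biaryl phosphine and the favourable six-membered ring).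

**Step 10**
Reactants: 14 hexa-O-methoxymethyl cassigarol E
Product: 15 cassigarol E
Conditions: HCl (1.25 M in MeOH), THF/MeOH, 40 °C, argon
Reagents that add atoms: none
Why: acid-catalysed acetal exchange with methanol should cleave all six aryl methoxymethyl ethers as dimethoxymethane, as is usual for methoxymethyl-protected hydroxystilbenes; C-2 has no cation-stabilising para oxygen and stays fixed, and if the para-hydroxybenzylic C-3–O-4 bond ionised reversibly, reclosure would return the more stable trans-diequatorial ring, so the (2R,3R) configuration and the E alkene should be kept.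

**Compound list**

1 | 3',5'-dihydroxyacetophenone, 1-(3,5-dihydroxyphenyl)ethan-1-one | CC(=O)c1cc(O)cc(O)c1 | starting material
2 | 3',5'-bis(methoxymethoxy)acetophenone, 1-[3,5-bis(methoxymethoxy)phenyl]ethan-1-one | CC(=O)c1cc(OCOC)cc(OCOC)c1 | intermediate
3 | 4-bromocatechol, 4-bromobenzene-1,2-diol | Oc1ccc(Br)cc1O | starting material
4 | 4-bromo-1,2-bis(methoxymethoxy)benzene | COCOc1ccc(Br)cc1OCOC | intermediate
5 | tetrakis(methoxymethoxy)deoxybenzoin, 1-[3,5-bis(methoxymethoxy)phenyl]-2-[3,4-bis(methoxymethoxy)phenyl]ethan-1-one | O=C(Cc1ccc(OCOC)c(OCOC)c1)c1cc(OCOC)cc(OCOC)c1 | intermediate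
6 | diazo ketone, 2-diazo-1-[3,5-bis(methoxymethoxy)phenyl]-2-[3,4-bis(methoxymethoxy)phenyl]ethan-1-one | O=C(C(=[N+]=[N-])c1ccc(OCOC)c(OCOC)c1)c1cc(OCOC)cc(OCOC)c1 | intermediate
7 | 2-bromo-5-iodophenol | Oc1cc(I)ccc1Br | starting material
8 | racemic α-aryloxy ketone, 2-(2-bromo-5-iodophenoxy)-1-[3,5-bis(methoxymethoxy)phenyl]-2-[3,4-bis(methoxymethoxy)phenyl]ethan-1-one | O=C(C(Oc1cc(I)ccc1Br)c1ccc(OCOC)c(OCOC)c1)c1cc(OCOC)cc(OCOC)c1 | intermediate
9 | threo aryloxy alcohol, (1R,2R)-2-(2-bromo-5-iodophenoxy)-1-[3,5-bis(methoxymethoxy)phenyl]-2-[3,4-bis(methoxymethoxy)phenyl]ethan-1-ol | O[C@H](c1cc(OCOC)cc(OCOC)c1)[C@H](Oc1cc(I)ccc1Br)c1ccc(OCOC)c(OCOC)c1 | intermediate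
10 | 3,5-dihydroxybenzaldehyde | O=Cc1cc(O)cc(O)c1 | starting material
11 | 3,5-bis(methoxymethoxy)benzaldehyde | O=Cc1cc(OCOC)cc(OCOC)c1 | intermediate
12 | 3,5-bis(methoxymethoxy)styrene, 1-ethenyl-3,5-bis(methoxymethoxy)benzene | C=Cc1cc(OCOC)cc(OCOC)c1 | intermediate
13 | open-chain Heck product, (1R,2R)-2-{2-bromo-5-[(E)-2-[3,5-bis(methoxymethoxy)phenyl]ethenyl]phenoxy}-1-[3,5-bis(methoxymethoxy)phenyl]-2-[3,4-bis(methoxymethoxy)phenyl]ethan-1-ol | O[C@H](c1cc(OCOC)cc(OCOC)c1)[C@H](Oc1cc(/C=C/c2cc(OCOC)cc(OCOC)c2)ccc1Br)c1ccc(OCOC)c(OCOC)c1 | intermediate
14 | hexa-O-methoxymethyl cassigarol E, (2R,3R)-3-[3,4-bis(methoxymethoxy)phenyl]-2-[3,5-bis(methoxymethoxy)phenyl]-6-{(E)-2-[3,5-bis(methoxymethoxy)phenyl]ethenyl}-2,3-dihydro-1,4-benzodioxine | COCOc1cc(OCOC)cc(/C=C/c2ccc3c(c2)O[C@H](c2ccc(OCOC)c(OCOC)c2)[C@@H](c2cc(OCOC)cc(OCOC)c2)O3)c1 | intermediate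
15 | cassigarol E, (2R,3R)-3-(3,4-dihydroxyphenyl)-2-(3,5-dihydroxyphenyl)-6-[(E)-2-(3,5-dihydroxyphenyl)ethenyl]-2,3-dihydro-1,4-benzodioxine | Oc1cc(O)cc(/C=C/c2ccc3c(c2)O[C@H](c2ccc(O)c(O)c2)[C@@H](c2cc(O)cc(O)c2)O3)c1 | target

**Totals**

Total step count: 10.
Longest linear sequence: 7 steps (steps 1, 3, 4, 5, 6, 9, 10).

**Steps most likely to fail**

1. Step 9. What may go wrong: β-hydride elimination from the palladium alkoxide (the carbinol is oxidised and the C–Br bond reduced), or a second Heck coupling at the C–Br bond before ring closure. Fallback, setting out from 9 and coming back at 14: the two events are separated and the metal of the C–O step is changed. A Heck coupling of 9 with 12 at the C–I bond only (Pd(OAc)2, P(o-tol)3, Et3N, MeCN, 80 °C) should allow isolation of the open-chain Heck product 13. A copper-catalysed Ullmann-type intramolecular etherification (CuI, 3,4,7,8-tetramethyl-1,10-phenanthroline, Cs2CO3, toluene, 110 °C) should then close ring C to 14 through a copper alkoxide that is not prone to β-hydride elimination. This fallback makes no compound outside the list (F0).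

2. Step 6. What may go wrong: erythro instead of threo selectivity in the dynamic kinetic resolution (a mismatch between the catalyst-controlled hydride delivery and the preferred α-epimer), which would lead to the cis ring. Fallback, setting out from 8 and coming back at 9: reduction of 8 with the enantiomeric catalyst RuCl[(R,R)-TsDPEN](p-cymene) under the same conditions should then give the (1S,2R)-erythro aryloxy alcohol F1. Mitsunobu inversion of its carbinol (PPh3, DIAD, 4-nitrobenzoic acid, THF, 0 °C) should give the (1R,2R)-4-nitrobenzoate F2, and methanolysis (K2CO3, MeOH, rt) should release 9.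

3. Step 5. What may go wrong: Wolff rearrangement or dimerisation of the rhodium carbenoid outruns O–H insertion into the hindered, weakly nucleophilic ortho-bromophenol. Fallback, setting out from 5 and coming back at 8: the diazo compound is bypassed by an ionic etherification. Enolate bromination of 5 (LiHMDS, THF, −78 °C, then N-bromosuccinimide) should give the racemic α-bromo ketone F3, whose activated benzylic bromide should be displaced by the potassium phenoxide of 7 (K2CO3, acetone, rt) to give 8.

**Further compounds**

F0 | step 9 | none | none
F1 | step 6 | (1S,2R)-2-(2-bromo-5-iodophenoxy)-1-[3,5-bis(methoxymethoxy)phenyl]-2-[3,4-bis(methoxymethoxy)phenyl]ethan-1-ol | O[C@@H](c1cc(OCOC)cc(OCOC)c1)[C@H](Oc1cc(I)ccc1Br)c1ccc(OCOC)c(OCOC)c1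
F2 | step 6 | (1R,2R)-2-(2-bromo-5-iodophenoxy)-1-[3,5-bis(methoxymethoxy)phenyl]-2-[3,4-bis(methoxymethoxy)phenyl]ethyl 4-nitrobenzoate | O=C(O[C@H](c1cc(OCOC)cc(OCOC)c1)[C@H](Oc1cc(I)ccc1Br)c1ccc(OCOC)c(OCOC)c1)c1ccc(cc1)[N+](=O)[O-]
F3 | step 5 | racemic 2-bromo-2-[3,4-bis(methoxymethoxy)phenyl]-1-[3,5-bis(methoxymethoxy)phenyl]ethan-1-one | O=C(C(Br)c1ccc(OCOC)c(OCOC)c1)c1cc(OCOC)cc(OCOC)c1
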